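The runs are calculated from invented constants, and the scatter is random.

Ask what the end of a flask must be before asking how fast it gets there. Friday's flask was still standing, and I had to say what it held at 4.0 d and which move would add product.

| flask | starting material | coupling partner | free catalyst | temperature | remark | time |
|---|---|---|---|---|---|---|
| Friday's | 0.050 M | 0.040 M | 5 mM | 25 °C | the very flask that is asked about, followed so far |  |
| Monday's | 0.10 M | 0.040 M | 5 mM | 10 °C | run made earlier |  |
| flask | 0.050 M | 0.0400 M | 5.0 mM | 25 °C |  | 4.0 d |

| run | time / h | product / % | starting material / % |
|---|---|---|---|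
| Friday's | 5.00 | 77.7 | 22.1 |
| Friday's | 8.00 | 78.9 | 20.6 |
| Friday's | 15.0 | 79.8 | 21.1 |
| Friday's | 30.0 | 80.3 | 19.3 |
| Friday's | 60.0 | 79.7 | 19.9 |
| Monday's | 0.833 | 5.1 | 94.3 |
| Monday's | 3.00 | 19.9 | 80.4 |
| Monday's | 5.00 | 28.0 | 71.4 |
| Monday's | 8.00 | 36.0 | 63.6 |
| Monday's | 10.0 | 37.3 | 62.4 |

(scatter of a reading: 0.5 percentage points)

- product, in percent of the starting material first charged, at 4.0 d
- what to do for the largest gain in product; "none" if nothing gains more than 2 percentage points (ash / maple / alder / birch / elm / none)
- product present, with what was taken out counted in, in percent of the starting material first charged, after alder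
- product present, with what was taken out counted in, in percent of the starting material first charged, after elm

- ash: at 4.0 d add coupling partner, 50.0 % of the amount charged, then wait 8.0 d
- maple: at 4.0 d raise the temperature by 25 K, then wait 8.0 d
- alder: at 4.0 d take out 90 % of the product then present, then wait 8.0 d
- birch: change nothing and wait 8.0 d more
- elm: at 4.0 d add free catalyst, 100 % of the amount charged, then wait 8.0 d

- what is taken out of product is counted as made
- the numbers in the tables scatter with a standard deviation of 0.5 percentage points
- additions bring no volume worth counting

I bracketed the product in Friday's flask. From above I took 80.0 %, the partner ceiling: the charge of coupling partner over the charge of starting material, if one partner goes into each product and coupling partner is the limiting reagent. From below I took the last 3 product readings of Friday's run, which averaged 79.9 %. Product and starting material together read 99.6 % at the last reading of Friday's run, so I saw no third sink in that run. The gap of 0.100 percentage points was smaller than the scatter of 0.5 points, and the two bounds came from different things: charges and readings.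

Monday's run read 37.3 % at its last reading, below its own ceiling of 40.0 %. One doubt stayed. Both runs charged 8.00 partners per catalyst, so these charges did not tell a ceiling set by the coupling partner from a catalyst that stopped after that many turnovers.

Birch, maple, alder and elm added no coupling partner, so I left the ceiling at 80.0 %. By this reckoning ash lifted it to 120 %, but the charge of starting material capped that at 100 %, an expected gain of 20 points.

The forecast gave 80 %, at the top of my bracket, and chose ash, with 80 % after alder and 80 % after elm. Its ground was the shared plateau, “so the coupling partner is used up”.

The flask gave 80.0 %, on the ceiling of 80.0 %. Ash gained 20 points, while alder stood at 80.0 % and elm at 80.0 %.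

    catalyst intermediate A ⇌ catalyst intermediate B (K = 1.00, k = 0.310 min⁻¹, Ea = 90.0 kJ mol⁻¹, ΔH = 5.00 kJ mol⁻¹)
    coupling partner + free catalyst → catalyst intermediate A (k = 6.80 M⁻¹ min⁻¹, Ea = 51.0 kJ mol⁻¹)
    starting material + catalyst intermediate B → catalyst intermediate C (k = 130 M⁻¹ min⁻¹, Ea = 56.0 kJ mol⁻¹)
    catalyst intermediate C → free catalyst + product (k = 2.40 min⁻¹, Ea = 68.0 kJ mol⁻¹)
    free catalyst ⇌ dormant form (K = 2.10, k = 0.0180 min⁻¹, Ea = 101 kJ mol⁻¹, ΔH = −71.0 kJ mol⁻¹)
    (constants at 25 °C)

As the flask stood at 96.0 h, its slowest mode had a half-life of 1.05 h, far shorter than the 4.0 d waited. At that time 0 % of the coupling partner charged and 20 % of the starting material charged were left. For the neighbour charged with 0.024 M of coupling partner, the ceiling scaled to 48.0 %. That neighbour gave 48.0 % at 4.0 d.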